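**Plan**

1. Retrosynthetic cuts, in order: the two benzoate C–O bonds and the acetal-masked hydroxyls; the ring alkene C2=C3 (ring-closing metathesis of an octa-1,7-diene); the two terminal =CH2 carbons (sulfonium-ylide homologation of an epoxide on the C3 side, Wittig methylenation of a lactol on the C2 side); last, the exocyclic C1–CH2O bond, by aldol of a masked aldose with formaldehyde, back to diacetone-D-mannose.
2. Forward: the exocyclic C–C bond is made first, on the furanose; the chain is then extended by one carbon at each end; the only carbocycle arises in step 8; benzoylation and acetal hydrolysis close the route.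
3. Mapping: ring atoms C2–C1–C6–C5–C4–C3 of the target are C-1 to C-6 of D-mannose (m-1 … m-6); the CH2O carbon is formaldehyde.
4. Stereochemistry: C4, C5 and C6 are m-5, m-4 and m-3 of D-mannose and are never touched; the quaternary C1 (m-2) is set in step 1 with retention of the O-2 sense, enforced by the cis-fused dioxolane/furanose.
5. Enabling feature: C1 is a carbinol carbon flanked by an sp2 CH (C2, which can sit at the aldehyde oxidation level) and by C6 carrying a cis hydroxyl. Tying O-1/O-6 into a dioxolane fused to a furanose lactol (temporary rings, taken out in steps 3 and 11) leaves the C1–H as the single enolisable hydrogen of a masked aldehyde.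

Key step: step 1

Locants: m-n is carbon n of D-mannose and is used in the Why lines; compound names use their own systematic numbering.
Assumption: lactols 4 and 5 are anomeric mixtures that react through one open-chain aldehyde; the α-anomer is drawn.

**Route**

Step 1
Reactants: 1 2,3:5,6-di-O-isopropylidene-α-D-mannofuranose; 2 formaldehyde (37 % aqueous)
Product: 4 2-C-(hydroxymethyl)-2,3:5,6-di-O-isopropylidene-α-D-mannofuranose, via open-chain aldol aldehyde 3 (not isolated)
Conditions: aq. CH2O (excess), K2CO3, MeOH, 65 °C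
Reagents that add atoms: none
Why: Carbonate opens the lactol to its aldehydo form, the only α-hydrogen (at m-2, target C1) is removed, and the enolate adds to formaldehyde to give aldehyde 3, which recloses; the closest known reaction type is the crossed (Tollens-type) aldol of 2,3-O-isopropylidene aldofuranoses with formaldehyde that gives 2-C-hydroxymethyl branched sugars. The only ring closed is the furanose lactol, by 5-exo-trig addition of O-4 to the aldehyde carbon. The new quaternary centre is controlled by the dioxolane: O-2 is held by the acetal and formaldehyde should enter on the dioxolane face anti to the m-4 side chain, so the CH2OH takes the place of the former H-2 (D-manno sense retained). The other diastereomer would need a trans-fused lactol, cannot close, and can return through the reversible aldol. The step needs mono-hydroxymethylation without Cannizzaro reduction: m-2 carries the single enolisable hydrogen and becomes quaternary, and the product aldehyde is shielded from hydride transfer because it rests as the lactol.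

Step 2
Reactants: 4 2-C-(hydroxymethyl)-2,3:5,6-di-O-isopropylidene-α-D-mannofuranose
Product: 5 2-C-[(tert-butyldiphenylsilyloxy)methyl]-2,3:5,6-di-O-isopropylidene-α-D-mannofuranose
Conditions: TBDPSCl (1.1 equiv), imidazole, DMF, 0 °C to rt
Reagents that add atoms: tert-butyl(chloro)diphenylsilane, CC(C)(C)[Si](Cl)(c1ccccc1)c1ccccc1
Why: Chemoselective silyl ether formation, since a bulky silyl chloride should react much faster with the primary hydroxyl than with the hemiacetal hydroxyl, and capping this β-oxygen blocks retro-aldol loss of formaldehyde in the basic step that follows.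

Step 3
Reactants: 5 2-C-[(tert-butyldiphenylsilyloxy)methyl]-2,3:5,6-di-O-isopropylidene-α-D-mannofuranose
Product: 6 3-C-[(tert-butyldiphenylsilyloxy)methyl]-1,2-dideoxy-3,4:6,7-di-O-isopropylidene-D-manno-hept-1-enitol (5-OH free)
Conditions: Ph3PCH3Br, KOtBu, THF, 0 °C to 50 °C
Reagents that add atoms: methyltriphenylphosphonium bromide, C[P+](c1ccccc1)(c1ccccc1)c1ccccc1.[Br-]
Why: Wittig methylenation of the lactol through its open-chain aldehyde, which has no α-hydrogen and so cannot epimerise or eliminate; m-1 becomes the future ring carbon C2 and the m-4 hydroxyl is released.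

Step 4
Reactants: 6 3-C-[(tert-butyldiphenylsilyloxy)methyl]-1,2-dideoxy-3,4:6,7-di-O-isopropylidene-D-manno-hept-1-enitol
Product: 7 3-C-[(tert-butyldiphenylsilyloxy)methyl]-1,2-dideoxy-3,4:6,7-di-O-isopropylidene-5-O-(methoxymethyl)-D-manno-hept-1-enitol
Conditions: MOMCl, iPr2NEt, Bu4NI (cat.), CH2Cl2, 0 °C to 40 °C
Reagents that add atoms: chloromethyl methyl ether, COCCl
Why: Methoxymethyl ether formation at the only free hydroxyl, which keeps O-4 of mannose (target O-5) out of a Payne rearrangement in steps 6 and 7 and out of the benzoylation in step 10.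

Step 5
Reactants: 7 3-C-[(tert-butyldiphenylsilyloxy)methyl]-1,2-dideoxy-3,4:6,7-di-O-isopropylidene-5-O-(methoxymethyl)-D-manno-hept-1-enitol
Product: 8 3-C-[(tert-butyldiphenylsilyloxy)methyl]-1,2-dideoxy-3,4-O-isopropylidene-5-O-(methoxymethyl)-D-manno-hept-1-enitol (6,7-diol)
Conditions: AcOH/H2O 7:3, rt to 40 °C
Reagents that add atoms: none
Why: Selective acid hydrolysis, since a terminal isopropylidene acetal should cleave much faster than the internal one on the fully substituted carbon, while MOM and TBDPS ethers are stable to aqueous acetic acid.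

Step 6
Reactants: 8 3-C-[(tert-butyldiphenylsilyloxy)methyl]-1,2-dideoxy-3,4-O-isopropylidene-5-O-(methoxymethyl)-D-manno-hept-1-enitol
Product: 10 6,7-anhydro-3-C-[(tert-butyldiphenylsilyloxy)methyl]-1,2-dideoxy-3,4-O-isopropylidene-5-O-(methoxymethyl)-D-manno-hept-1-enitol, via primary monotosylate 9 (not isolated)
Conditions: TsCl, Et3N, Bu2SnO (cat.), CH2Cl2, 0 °C to rt; then K2CO3, MeOH, rt
Reagents that add atoms: none
Why: Tin-catalysed sulfonylation goes to the primary hydroxyl of the 1,2-diol and carbonate then closes the epoxide by intramolecular SN2 at the CH2 carbon, so the C–O bond at m-5 is never broken and its configuration is kept.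

Step 7
Reactants: 10 6,7-anhydro-3-C-[(tert-butyldiphenylsilyloxy)methyl]-1,2-dideoxy-3,4-O-isopropylidene-5-O-(methoxymethyl)-D-manno-hept-1-enitol
Product: 11 3-C-[(tert-butyldiphenylsilyloxy)methyl]-1,2,7,8-tetradeoxy-3,4-O-isopropylidene-5-O-(methoxymethyl)-D-manno-octa-1,7-dienitol (6-OH free)
Conditions: Me3SI (5 equiv), n-BuLi (4.8 equiv), THF, −10 °C (ylide preformed) to rt
Reagents that add atoms: trimethylsulfonium iodide, C[S+](C)C.[I-]
Why: Sulfonium-ylide homologation of a terminal epoxide: the methylide opens the epoxide at the CH2 carbon and the resulting oxido sulfonium ylide eliminates dimethyl sulfide to the allylic alcohol, without touching m-5.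

Step 8
Reactants: 11 3-C-[(tert-butyldiphenylsilyloxy)methyl]-1,2,7,8-tetradeoxy-3,4-O-isopropylidene-5-O-(methoxymethyl)-D-manno-octa-1,7-dienitol
Product: 12 1-C-[(tert-butyldiphenylsilyloxy)methyl]-1,6-O-isopropylidene-5-O-(methoxymethyl)cyclohex-2-ene-1,4,5,6-tetrol (target ring numbering and configuration, 4-OH free)
Conditions: Grubbs second-generation catalyst (5 mol %), CH2Cl2 (5 mM), 40 °C
Reagents that add atoms: none
Why: Ring-closing metathesis of the 1,7-diene to the cyclohexene; the cis-fused dioxolane pre-organises the chain, and the unhindered allylic-alcohol alkene should load the catalyst, which is then delivered intramolecularly to the vinyl group on the quaternary carbon.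

Step 9
Reactants: 12 1-C-[(tert-butyldiphenylsilyloxy)methyl]-1,6-O-isopropylidene-5-O-(methoxymethyl)cyclohex-2-ene-1,4,5,6-tetrol
Product: 13 1-C-(hydroxymethyl)-1,6-O-isopropylidene-5-O-(methoxymethyl)cyclohex-2-ene-1,4,5,6-tetrol (primary OH and 4-OH free)
Conditions: TBAF, THF, 0 °C to rt
Reagents that add atoms: none
Why: Fluoride-induced cleavage of the silyl ether, to which MOM ether, acetonide and alkene are inert.

Step 10
Reactants: 13 1-C-(hydroxymethyl)-1,6-O-isopropylidene-5-O-(methoxymethyl)cyclohex-2-ene-1,4,5,6-tetrol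
Product: 14 4-O-benzoyl-1-C-(benzoyloxymethyl)-1,6-O-isopropylidene-5-O-(methoxymethyl)cyclohex-2-ene-1,4,5,6-tetrol
Conditions: BzCl (3 equiv), pyridine, DMAP (cat.), CH2Cl2, 0 °C to rt
Reagents that add atoms: benzoyl chloride, O=C(Cl)c1ccccc1
Why: DMAP-catalysed acylation of the primary and the allylic secondary hydroxyl, the only two free hydroxyls, which places both benzoates where the target has them.

Step 11
Reactants: 14 4-O-benzoyl-1-C-(benzoyloxymethyl)-1,6-O-isopropylidene-5-O-(methoxymethyl)cyclohex-2-ene-1,4,5,6-tetrol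
Product: 15 [(1S,4R,5S,6S)-4-(benzoyloxy)-1,5,6-trihydroxycyclohex-2-en-1-yl]methyl benzoate (target)
Conditions: TFA/H2O 9:1, 0 °C to rt
Reagents that add atoms: none
Why: Acid hydrolysis of the isopropylidene and methoxymethyl acetals; benzoates are stable to aqueous acid, and acyl migration to the neighbouring cis hydroxyl is base-promoted and should be slow under these conditions.

**Compound list**

1 | 2,3:5,6-di-O-isopropylidene-α-D-mannofuranose (diacetone-D-mannose) | O[C@@H]1[C@H]2OC(C)(C)O[C@H]2[C@H](O1)[C@H]3COC(C)(C)O3 | starting material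
2 | formaldehyde (37 % aqueous solution) | C=O | starting material
3 | 2-C-(hydroxymethyl)-2,3:5,6-di-O-isopropylidene-aldehydo-D-mannose (open-chain aldol aldehyde, not isolated) | O=C[C@@]1(CO)OC(C)(C)O[C@H]1[C@H](O)[C@H]2COC(C)(C)O2 | intermediate
4 | 2-C-(hydroxymethyl)-2,3:5,6-di-O-isopropylidene-α-D-mannofuranose | O[C@@H]1[C@@]2(CO)OC(C)(C)O[C@H]2[C@H](O1)[C@H]3COC(C)(C)O3 | intermediate
5 | 2-C-[(tert-butyldiphenylsilyloxy)methyl]-2,3:5,6-di-O-isopropylidene-α-D-mannofuranose | O[C@@H]1[C@@]2(CO[Si](c3ccccc3)(c4ccccc4)C(C)(C)C)OC(C)(C)O[C@H]2[C@H](O1)[C@H]5COC(C)(C)O5 | intermediate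
6 | 3-C-[(tert-butyldiphenylsilyloxy)methyl]-1,2-dideoxy-3,4:6,7-di-O-isopropylidene-D-manno-hept-1-enitol | C=C[C@@]1(CO[Si](c2ccccc2)(c3ccccc3)C(C)(C)C)OC(C)(C)O[C@H]1[C@H](O)[C@H]4COC(C)(C)O4 | intermediate
7 | 5-O-(methoxymethyl) ether of 6 | C=C[C@@]1(CO[Si](c2ccccc2)(c3ccccc3)C(C)(C)C)OC(C)(C)O[C@H]1[C@H](OCOC)[C@H]4COC(C)(C)O4 | intermediate
8 | 3-C-[(tert-butyldiphenylsilyloxy)methyl]-1,2-dideoxy-3,4-O-isopropylidene-5-O-(methoxymethyl)-D-manno-hept-1-enitol (6,7-diol) | C=C[C@@]1(CO[Si](c2ccccc2)(c3ccccc3)C(C)(C)C)OC(C)(C)O[C@H]1[C@H](OCOC)[C@H](O)CO | intermediate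
9 | 7-O-(p-toluenesulfonyl) derivative of 8 (not isolated) | C=C[C@@]1(CO[Si](c2ccccc2)(c3ccccc3)C(C)(C)C)OC(C)(C)O[C@H]1[C@H](OCOC)[C@H](O)COS(=O)(=O)c4ccc(C)cc4 | intermediate
10 | 6,7-anhydro-3-C-[(tert-butyldiphenylsilyloxy)methyl]-1,2-dideoxy-3,4-O-isopropylidene-5-O-(methoxymethyl)-D-manno-hept-1-enitol | C=C[C@@]1(CO[Si](c2ccccc2)(c3ccccc3)C(C)(C)C)OC(C)(C)O[C@H]1[C@H](OCOC)[C@H]4CO4 | intermediate
11 | 3-C-[(tert-butyldiphenylsilyloxy)methyl]-1,2,7,8-tetradeoxy-3,4-O-isopropylidene-5-O-(methoxymethyl)-D-manno-octa-1,7-dienitol | C=C[C@@]1(CO[Si](c2ccccc2)(c3ccccc3)C(C)(C)C)OC(C)(C)O[C@H]1[C@H](OCOC)[C@H](O)C=C | intermediate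
12 | 1-C-[(tert-butyldiphenylsilyloxy)methyl]-1,6-O-isopropylidene-5-O-(methoxymethyl)cyclohex-2-ene-1,4,5,6-tetrol (configuration as in 15) | C1=C[C@@]2(CO[Si](c3ccccc3)(c4ccccc4)C(C)(C)C)OC(C)(C)O[C@H]2[C@H](OCOC)[C@@H]1O | intermediate
13 | 1-C-(hydroxymethyl)-1,6-O-isopropylidene-5-O-(methoxymethyl)cyclohex-2-ene-1,4,5,6-tetrol (configuration as in 15) | C1=C[C@@]2(CO)OC(C)(C)O[C@H]2[C@H](OCOC)[C@@H]1O | intermediate
14 | 4-O-benzoyl-1-C-(benzoyloxymethyl)-1,6-O-isopropylidene-5-O-(methoxymethyl)cyclohex-2-ene-1,4,5,6-tetrol (configuration as in 15) | C1=C[C@@]2(COC(=O)c3ccccc3)OC(C)(C)O[C@H]2[C@H](OCOC)[C@@H]1OC(=O)c4ccccc4 | intermediate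
15 | [(1S,4R,5S,6S)-4-(benzoyloxy)-1,5,6-trihydroxycyclohex-2-en-1-yl]methyl benzoate | O=C(OC[C@@]1(O)C=C[C@@H](OC(=O)c2ccccc2)[C@@H](O)[C@@H]1O)c1ccccc1 | target

**Count and risks**

Total step count: 11. Longest linear sequence: 11 steps (fully linear from 1).

Step 7. The ylide attack at the epoxide next to the branched, MOM-bearing carbon may stall, or the ylide may be used up by proton transfer, so that homologation does not go to completion. The fallback sets out from diol 8 and comes back at 11, and replaces epoxide homologation by olefination of an aldehyde. 4-Methoxybenzaldehyde dimethyl acetal with PPTS in CH2Cl2 should give the 6,7-O-(4-methoxybenzylidene) acetal F1 (mixture at the acetal carbon). DIBAL-H at −78 °C should open it at the less hindered oxygen to the 6-O-(4-methoxybenzyl) ether with free 7-OH F2. Dess–Martin oxidation should give the 6-O-(4-methoxybenzyl) aldehyde F3, Wittig methylenation at −78 to 0 °C the 6-O-(4-methoxybenzyl) diene F4, and DDQ in wet CH2Cl2 should release 11.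

Step 8. Ruthenium-hydride isomerisation of the free allylic alcohol to an ethyl ketone, or unproductive chelation of the catalyst, may outrun closure onto the hindered vinyl group. The fallback sets out from 11 and comes back at 14; the order of acylation and cyclisation is inverted, so the ring is closed on an ester with no hydroxyl present. BzCl/pyridine/DMAP should give the 6-O-benzoyl diene F5, metathesis (same catalyst, toluene, 80 °C) the cyclohexenyl benzoate F6, TBAF buffered with AcOH the primary alcohol F7, and a second benzoylation 14.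

Step 3. The ring–chain equilibrium of the α-quaternary lactol may lie far on the ring side and the ylide add reversibly and slowly, so that base-induced silyl migration competes with olefination. The fallback sets out from 5 and comes back at 6 by addition and separate elimination (Peterson olefination). (Trimethylsilyl)methyllithium in excess should add irreversibly to the aldehyde form and give the β-hydroxysilane diol F8 (mixture at the new carbinol carbon, which is lost again); KH in THF should then effect syn-elimination to alkene 6.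

**Further compounds**

F1 | step 7 | 6,7-O-(4-methoxybenzylidene) acetal of 8 | C=C[C@@]1(CO[Si](c2ccccc2)(c3ccccc3)C(C)(C)C)OC(C)(C)O[C@H]1[C@H](OCOC)[C@H]4COC(c5ccc(OC)cc5)O4
F2 | step 7 | 6-O-(4-methoxybenzyl) ether of 8 with free 7-OH | C=C[C@@]1(CO[Si](c2ccccc2)(c3ccccc3)C(C)(C)C)OC(C)(C)O[C@H]1[C@H](OCOC)[C@H](OCc4ccc(OC)cc4)CO
F3 | step 7 | 6-O-(4-methoxybenzyl) aldehyde from F2 | C=C[C@@]1(CO[Si](c2ccccc2)(c3ccccc3)C(C)(C)C)OC(C)(C)O[C@H]1[C@H](OCOC)[C@H](OCc4ccc(OC)cc4)C=O
F4 | step 7 | 6-O-(4-methoxybenzyl) ether of 11 | C=C[C@@]1(CO[Si](c2ccccc2)(c3ccccc3)C(C)(C)C)OC(C)(C)O[C@H]1[C@H](OCOC)[C@H](OCc4ccc(OC)cc4)C=C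
F5 | step 8 | 6-O-benzoate of 11 | C=C[C@@]1(CO[Si](c2ccccc2)(c3ccccc3)C(C)(C)C)OC(C)(C)O[C@H]1[C@H](OCOC)[C@H](OC(=O)c4ccccc4)C=C
F6 | step 8 | 4-O-benzoate of 12 | C1=C[C@@]2(CO[Si](c3ccccc3)(c4ccccc4)C(C)(C)C)OC(C)(C)O[C@H]2[C@H](OCOC)[C@@H]1OC(=O)c5ccccc5
F7 | step 8 | 4-O-benzoate of 13 with free primary OH | C1=C[C@@]2(CO)OC(C)(C)O[C@H]2[C@H](OCOC)[C@@H]1OC(=O)c3ccccc3
F8 | step 3 | β-hydroxysilane diol from 5 and (trimethylsilyl)methyllithium | C[Si](C)(C)CC(O)[C@@]1(CO[Si](c2ccccc2)(c3ccccc3)C(C)(C)C)OC(C)(C)O[C@H]1[C@H](O)[C@H]4COC(C)(C)O4
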